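**Assumptions (one line each)**
- The SMILES has 19 chain carbons plus the ring carbon, so the substituent is n‑nonadecyl (C19H39).
- The target is achiral. The only stereocentre in the route is the quaternary carbinol of 3 and 5, which is racemic and destroyed on aromatisation in Step 3.

## Retrosynthetic overview
1. The target 2‑hydroxy‑5‑methoxy‑3‑nonadecyl‑1,4‑benzoquinone comes from selective O‑dealkylation of the 2‑isopropoxy quinone, where the isopropyl group serves as a removable OH surrogate.
2. The fully substituted quinone ring is built in one thermal step by a Moore/Liebeskind cyclobutenone ring expansion. This is a 4π ring opening to a dienylketene, then a 6π closure.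
3. The cyclobutenone comes from diisopropyl squarate by two sequential 1,2‑additions, first 1‑methoxyvinyllithium and then nonadecyllithium with mild acid. The only ring formed is the benzene ring, and its substituent pattern is fixed by the cyclobutenone.

## Route

**Step 1**
Reactants: 1 (diisopropyl squarate); 2 (methyl vinyl ether, used as its α‑lithio derivative)
Product: 3 (4‑(TBSO)‑4‑(1‑methoxyvinyl)‑2,3‑diisopropoxycyclobut‑2‑en‑1‑one, racemic)
Conditions: 2, t‑BuLi, THF, −65 → 0 °C; cool to −78 °C, add 1; then TBSCl, DMPU, −78 °C → rt
Reagents that add atoms: TBSCl, CC(C)(C)[Si](C)(C)Cl (adds TBS)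
Why: 1,2‑addition of the α‑alkoxyvinyllithium to the squarate C=O, with the alkoxide trapped as its TBS ether. The silyl ether keeps the C4 carbinol from ionising in Step 2, so only the carbinol from the alkyl addition can ionise.

**Step 2**
Reactants: 3; 4 (1‑bromononadecane, converted to n‑C19H39Li)
Product: 5 (4‑(TBSO)‑4‑(1‑methoxyvinyl)‑3‑nonadecyl‑2‑isopropoxycyclobut‑2‑en‑1‑one)
Conditions: 4, t‑BuLi (2 equiv), Et2O/THF, −78 °C; add 3, −78 °C, 1 h; then 10% aq. citric acid/THF, 0 °C, 10 min
Reagents that add atoms: water, O (supplies the new C=O oxygen; iPrOH is lost)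
Why: Proposed new method: RLi adds 1,2 to the vinylogous‑ester C=O. Mild acid ionises only that tertiary allylic carbinol to a vinylogous oxocarbenium, and water attacks the isopropoxy‑bearing carbon. Loss of iPrOH transposes the ketone and places the alkyl group on the alkene carbon next to the silyloxy‑bearing quaternary carbon. The closest known reaction is the Moore/Liebeskind squarate 1,2‑addition/acid rearrangement. The new element is an enol ether that must survive the deactivated, mild acid conditions, and a very long alkyl chain.

**Step 3**
Reactants: 5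
Product: 6 (3‑isopropoxy‑6‑methoxy‑2‑nonadecyl‑4‑(TBSO)phenol, i.e. 1‑hydroxy‑2‑iPrO‑3‑C19H39‑4‑TBSO‑5‑MeO‑benzene with H at C6)
Conditions: xylenes, 140 °C, 2 h, Ar
Reagents that add atoms: none
Why: Moore/Liebeskind ring expansion. Conrotatory 4π opening with outward rotation of the OTBS donor gives the (Z)‑dienylketene. The nucleophilic CH2 terminus of the enol ether then closes onto the ketene carbon by 6π electrocyclisation, and tautomerisation aromatises the ring. The ketene carbon becomes C–OH, flanked by C–OiPr and CH. The silyloxy carbon is flanked by the C–alkyl and C–OMe carbons, which is the target pattern.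

**Step 4**
Reactants: 6
Product: 7 (2‑isopropoxy‑5‑methoxy‑3‑nonadecyl‑1,4‑benzoquinone)
Conditions: TBAF, AcOH, THF, 0 °C; then Ag2O, rt
Reagents that add atoms: none
Why: Buffered fluoride desilylation gives the electron‑rich hydroquinone, which Ag2O oxidises in the same pot to the p‑quinone (oxidation state adjustment only; no stereocentre is involved).

**Step 5**
Reactants: 7
Product: 8 (Irisoquin‑C, 2‑hydroxy‑5‑methoxy‑3‑nonadecyl‑1,4‑benzoquinone)
Conditions: BCl3 (1.1 equiv), CH2Cl2, −78 → 0 °C, 30 min; then aq. NaHCO3 quench
Reagents that add atoms: none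
Why: Chelation‑assisted, SN1‑like Lewis‑acid cleavage of the secondary isopropyl vinylogous ester. The methyl ether at C5 is cleaved much more slowly under these conditions. No stereocentre is involved.

## Compound list
1 | diisopropyl squarate | CC(C)OC1=C(OC(C)C)C(=O)C1=O | starting material
2 | methyl vinyl ether | C=COC | starting material
3 | 4‑(TBSO)‑4‑(1‑methoxyvinyl)‑2,3‑diisopropoxycyclobut‑2‑en‑1‑one (racemic) | C=C(OC)C1(O[Si](C)(C)C(C)(C)C)C(=O)C(OC(C)C)=C1OC(C)C | intermediate
4 | 1‑bromononadecane | CCCCCCCCCCCCCCCCCCCBr | starting material
5 | 4‑(TBSO)‑4‑(1‑methoxyvinyl)‑3‑nonadecyl‑2‑isopropoxycyclobut‑2‑en‑1‑one (racemic) | CCCCCCCCCCCCCCCCCCCC1=C(OC(C)C)C(=O)C1(O[Si](C)(C)C(C)(C)C)C(OC)=C | intermediate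
6 | 3‑isopropoxy‑6‑methoxy‑2‑nonadecyl‑4‑silyloxy arene (mono‑TBS hydroquinone ether) | CCCCCCCCCCCCCCCCCCCC1=C(OC(C)C)C(O)=CC(OC)=C1O[Si](C)(C)C(C)(C)C | intermediate
7 | 2‑isopropoxy‑5‑methoxy‑3‑nonadecyl‑1,4‑benzoquinone | CCCCCCCCCCCCCCCCCCCC1=C(OC(C)C)C(=O)C=C(OC)C1=O | intermediate
8 | Irisoquin‑C | CCCCCCCCCCCCCCCCCCCC1=C(O)C(=O)C=C(OC)C1=O | target

**Total step count:** 5
**Longest linear sequence:** 5 steps (from diisopropyl squarate)

## Three steps most likely to fail
1. **Step 2.** The nonadecyllithium addition is hindered by the adjacent quaternary carbon, and the enol ether may not survive the acid ionisation.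
   - Fallback: change the order. Add nonadecyllithium to diisopropyl squarate and quench with TFAA to give 3‑nonadecyl‑4‑isopropoxycyclobutenedione, which needs no enol ether. Then add (Z)‑2‑methoxyvinyllithium (from the (Z)‑stannane), which adds at the carbonyl next to the OiPr carbon. Thermolysis, oxidation and BCl3 cleavage then give the same target.
2. **Step 3.** The ring expansion may give incomplete conversion or side reactions at 140 °C.
   - Fallback: abandon the ring expansion and use reductive alkylation of 2,5‑dihydroxy‑1,4‑benzoquinone with nonadecanal, followed by regioselective O‑methylation at the 5‑OH.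
3. **Step 5.** BCl3 may cleave the methyl ether along with the isopropyl ether.
   - Fallback: start from dibenzyl squarate so the C2 oxygen carries a benzyl group. Remove it by H2, Pd/C at the hydroquinone stage after desilylation, then oxidise in air to give the target.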